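**Retrosynthetic overview**

1. Lespeflorin B1 (18) ⇐ acid deprotection of 17 ⇐ twofold Stille prenylation at the C6 and C3' bromides of protected dihydroflavonol 15; the bromides are carried as robust placeholders for the prenyl groups through the acid and oxidant steps.
2. 15 ⇐ oxidation of the C4 methylene of silyl ether 13 ⇐ flavan-3-ol 12 ⇐ exchange of boron for oxygen with retention in the trans 3-boryl flavan 11.
3. The strategy rests on ring A holding the ether oxygen O1 on C8a and the benzylic carbon C4 on the neighbouring C4a, the two ends of an ortho-quinone methide, while C2–C3 is a trans-disubstituted two-carbon unit that maps onto an E alkene. Ring C is therefore cut at O1–C2 and C3–C4 into quinone methide 10 (from salicyl alcohol 3) and E-styrylboronate 9, with boron as the latent 3-OH.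
4. 3 ⇐ 5-bromo-2,4-dihydroxybenzaldehyde 1 (mono-MOM ether, NaBH4); 9 ⇐ 3-bromo-4-hydroxybenzaldehyde 4 (MOM ether, boron-Wittig olefination with diborylmethane 6).
5. Ring order: rings A and B are bought; ring C is the only ring formed, in step 5.

Key step: step 5

Assumption: the sense of induction of the chiral acid with this untested dienophile cannot be predicted; the route is written for the catalyst antipode that gives (2S,3S)-11, and a pilot run settles the choice.

**Route**

Step 1
Reactants: 1 5-bromo-2,4-dihydroxybenzaldehyde
Product: 2 5-bromo-2-hydroxy-4-(methoxymethoxy)benzaldehyde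
Conditions: MOMCl (1.1 equiv), K2CO3, acetone, 0 °C to rt
Reagents that add atoms: chloromethyl methyl ether (MOMCl), COCCl
Why: Williamson-type O-alkylation; the 4-hydroxyl (para to the formyl group, not hydrogen-bonded) is more acidic and more accessible than the 2-hydroxyl, which is locked in a hydrogen bond to the aldehyde oxygen, so one equivalent of MOMCl with a weak base should etherify O4 only.

Step 2
Reactants: 2 5-bromo-2-hydroxy-4-(methoxymethoxy)benzaldehyde
Product: 3 4-bromo-2-(hydroxymethyl)-5-(methoxymethoxy)phenol
Conditions: NaBH4, THF/MeOH, 0 °C; aq. NH4Cl work-up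
Reagents that add atoms: none
Why: Borohydride reduction of the aryl aldehyde to the primary benzylic alcohol; the aryl bromide and MOM acetal are inert, and the near-neutral work-up keeps the acid-sensitive salicyl alcohol from ionising early.

Step 3
Reactants: 4 3-bromo-4-hydroxybenzaldehyde
Product: 5 3-bromo-4-(methoxymethoxy)benzaldehyde
Conditions: MOMCl (1.2 equiv), K2CO3, acetone, rt
Reagents that add atoms: chloromethyl methyl ether (MOMCl), COCCl
Why: Williamson-type O-alkylation of the only phenol, giving an alkyl ether that remains a para donor for the positive charge that later develops at C2.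

Step 4
Reactants: 5 3-bromo-4-(methoxymethoxy)benzaldehyde; 6 bis(pinacolato)borylmethane
Product: 9 (E)-2-[3-bromo-4-(methoxymethoxy)styryl]-4,4,5,5-tetramethyl-1,3,2-dioxaborolane, via lithiated diborylmethane 7 (not isolated), via lithium alkoxide adduct 8 (not isolated)
Conditions: 6 (1.2 equiv), LiTMP (lithium 2,2,6,6-tetramethylpiperidide, 1.2 equiv), THF, 0 °C, 10 min; then 5, −78 °C to rt
Reagents that add atoms: none
Why: Boron-Wittig olefination; carbanion 7 adds to the aldehyde and the β-oxido gem-diboronate 8 loses boron and oxygen in a syn elimination through the less crowded arrangement to give the E alkenyl boronate, and because the amide base is consumed before 5 is added the aryl bromide and MOM ether are not touched.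

Step 5
Reactants: 3 4-bromo-2-(hydroxymethyl)-5-(methoxymethoxy)phenol; 9 (E)-2-[3-bromo-4-(methoxymethoxy)styryl]-4,4,5,5-tetramethyl-1,3,2-dioxaborolane
Product: 11 (2S,3S)-6-bromo-2-[3-bromo-4-(methoxymethoxy)phenyl]-7-(methoxymethoxy)-3-(4,4,5,5-tetramethyl-1,3,2-dioxaborolan-2-yl)chroman (2,3-trans), via ortho-quinone methide 10 (not isolated)
Conditions: 3,3'-bis(2,4,6-triisopropylphenyl)-1,1'-binaphthyl-2,2'-diyl N-(trifluoromethylsulfonyl)phosphoramide (10 mol %, enantiomer chosen for the configuration of 11), 9 (1.5 equiv), 5 Å molecular sieves, toluene, −20 °C to rt, slow addition of 3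
Reagents that add atoms: none
Why: Proposed new method: the strong chiral acid ionises the benzylic C–O bond of 3 (helped by the para 7-alkoxy group) to quinone methide 10, which stays hydrogen-bonded to the chiral anion and reacts as an electron-poor 1-oxadiene; its methide carbon (future C4) bonds to the boron-bearing alkene carbon of 9 (future C3) while positive charge builds at the benzylic carbon (future C2), onto which the quinone oxygen then closes. The nearest established chemistry is the hetero-Diels–Alder reaction of acid-generated ortho-quinone methides with plain styrenes or vinyl ethers under chiral phosphoric acid or N-triflylphosphoramide catalysis, which gives 2-substituted chromans; new here is a styrene carrying a β-pinacolboryl group, which should lower the alkene nucleophilicity only modestly and offers no way to stabilise charge at C3. Ring C closes as a concerted but asynchronous [4+2] cycloaddition (4π from C4=C4a–C8a=O, 2π from the alkene), which in its stepwise limit is attack of the phenolic oxygen on the C2 benzylic cation to form the six-membered ring. C2 and C3 should come out trans because addition across the E alkene is suprafacial (a stepwise closure would also prefer the diequatorial trans product), and their absolute configuration is set by the chiral anion, which holds the quinone methide oxygen by a hydrogen bond inside the pocket of its 3,3'-aryl groups, possibly with a second contact of its phosphoryl oxygen to boron, so that one face of the methide is open. The step needs regioselectivity (C4 to C3, O1 to C2), secured by the para-alkoxyaryl ring that stabilises charge at C2 only, and chemoselectivity for cycloaddition over self-condensation of 10 and over alkenyl transfer from boron, secured by slow addition of 3 to an excess of 9, by the bromine that blocks the ring position para to the phenol, and by the low Lewis acidity of the pinacol ester in the absence of base.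

Step 6
Reactants: 11 (2S,3S)-3-boryl flavan
Product: 12 (2R,3S)-6-bromo-2-[3-bromo-4-(methoxymethoxy)phenyl]-7-(methoxymethoxy)chroman-3-ol (2,3-trans)
Conditions: NaBO3·4H2O (4 equiv), THF/H2O (1:1), rt
Reagents that add atoms: sodium perborate tetrahydrate (NaBO3·4H2O), [Na+].[Na+].O[B-]1(O)OO[B-](O)(O)OO1.O.O.O.O.O.O
Why: Oxidation of the secondary alkyl boronate; the peroxide adds to boron and C3 migrates from boron to oxygen with retention, so the 3-hydroxyl keeps the trans relation to the 2-aryl group (the descriptor at C2 changes to R only through the priority change), while the mild base leaves MOM ethers and aryl bromides alone.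

Step 7
Reactants: 12 (2R,3S)-flavan-3-ol
Product: 13 (2R,3S)-6-bromo-2-[3-bromo-4-(methoxymethoxy)phenyl]-3-[(tert-butyldimethylsilyl)oxy]-7-(methoxymethoxy)chroman
Conditions: TBSCl, imidazole, DMAP (cat.), DMF, rt
Reagents that add atoms: tert-butyldimethylsilyl chloride (TBSCl), CC(C)(C)[Si](C)(C)Cl
Why: Silylation of the secondary alcohol, which blocks later oxidation of the α-hydroxy ketone to the flavonol; a silyl chloride is used because silyl triflates can cleave aryl MOM ethers.

Step 8
Reactants: 13 (2R,3S)-3-silyloxy flavan
Product: 15 (2R,3R)-6-bromo-2-[3-bromo-4-(methoxymethoxy)phenyl]-3-[(tert-butyldimethylsilyl)oxy]-7-(methoxymethoxy)chroman-4-one, via flavan-4-ol 14 (not isolated)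
Conditions: DDQ (3 equiv), CH2Cl2/pH 7 phosphate buffer (10:1), rt to 40 °C
Reagents that add atoms: water, O
Why: Benzylic oxidation with DDQ, the reaction type used for C4 oxidation of flavan-3-ol ethers; hydride abstraction from C4 gives a cation stabilised by O1 and the para 7-alkoxy group of ring A, water traps it as flavan-4-ol 14, which is a better hydride donor and should be oxidised on to the aryl ketone, whereas the C2 hydrogen sits on the less electron-rich ring B next to the bulky silyl ether; C2 and C3 are not touched (the C3 descriptor becomes R through the priority change only) and the buffer protects the MOM ethers from the acidic hydroquinone.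

Step 9
Reactants: 15 (2R,3R)-dibromo ketone; 16 tributyl(3-methylbut-2-en-1-yl)stannane
Product: 17 (2R,3R)-3-[(tert-butyldimethylsilyl)oxy]-7-(methoxymethoxy)-2-[4-(methoxymethoxy)-3-(3-methylbut-2-en-1-yl)phenyl]-6-(3-methylbut-2-en-1-yl)chroman-4-one
Conditions: 16 (2.6 equiv), Pd(PPh3)4 (10 mol %), degassed DMF, 95 °C
Reagents that add atoms: none
Why: Twofold Stille coupling; zerovalent palladium inserts into each aryl bromide, the allylic stannane transmetalates and reductive elimination at the unsubstituted carbon should give the linear prenyl groups, under neutral conditions that leave the base-sensitive α-silyloxy ketone and its two stereocentres untouched.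

Step 10
Reactants: 17 (2R,3R)-bis-prenyl protected dihydroflavonol
Product: 18 Lespeflorin B1, (2R,3R)-3,7-dihydroxy-2-[4-hydroxy-3-(3-methylbut-2-en-1-yl)phenyl]-6-(3-methylbut-2-en-1-yl)chroman-4-one
Conditions: 3 M aq. HCl/MeOH (1:4), 40 °C, monitored and stopped at full conversion
Reagents that add atoms: none
Why: Acid-catalysed methanolysis of the two aryl MOM acetals and of the silyl ether in one operation; dilute acid at mild temperature should stay below the threshold for cyclisation of the ortho-prenyl phenols to chromans, and the trans dihydroflavonol stereocentres are stable to acid.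

**Compound list**

1 | 5-bromo-2,4-dihydroxybenzaldehyde | O=Cc1cc(Br)c(O)cc1O | starting material
2 | 5-bromo-2-hydroxy-4-(methoxymethoxy)benzaldehyde | O=Cc1cc(Br)c(OCOC)cc1O | intermediate
3 | 4-bromo-2-(hydroxymethyl)-5-(methoxymethoxy)phenol | OCc1cc(Br)c(OCOC)cc1O | intermediate
4 | 3-bromo-4-hydroxybenzaldehyde | O=Cc1ccc(O)c(Br)c1 | starting material
5 | 3-bromo-4-(methoxymethoxy)benzaldehyde | O=Cc1ccc(OCOC)c(Br)c1 | intermediate
6 | bis(pinacolato)borylmethane | CC1(C)OB(CB2OC(C)(C)C(C)(C)O2)OC1(C)C | starting material
7 | lithio-bis(pinacolatoboryl)methane | [Li]C(B1OC(C)(C)C(C)(C)O1)B1OC(C)(C)C(C)(C)O1 | intermediate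
8 | lithium 1-[3-bromo-4-(methoxymethoxy)phenyl]-2,2-bis(pinacolatoboryl)ethoxide (racemic) | [Li]OC(c1ccc(OCOC)c(Br)c1)C(B1OC(C)(C)C(C)(C)O1)B1OC(C)(C)C(C)(C)O1 | intermediate
9 | (E)-2-[3-bromo-4-(methoxymethoxy)styryl]-4,4,5,5-tetramethyl-1,3,2-dioxaborolane | CC1(C)OB(/C=C/c2ccc(OCOC)c(Br)c2)OC1(C)C | intermediate
10 | 4-bromo-3-(methoxymethoxy)-6-methylidenecyclohexa-2,4-dien-1-one (ring A ortho-quinone methide) | C=C1C=C(Br)C(OCOC)=CC1=O | intermediate
11 | (2S,3S)-6-bromo-2-[3-bromo-4-(methoxymethoxy)phenyl]-7-(methoxymethoxy)-3-(4,4,5,5-tetramethyl-1,3,2-dioxaborolan-2-yl)chroman, 2,3-trans | COCOc1ccc([C@H]2Oc3cc(OCOC)c(Br)cc3C[C@@H]2B4OC(C)(C)C(C)(C)O4)cc1Br | intermediate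
12 | (2R,3S)-6-bromo-2-[3-bromo-4-(methoxymethoxy)phenyl]-7-(methoxymethoxy)chroman-3-ol, 2,3-trans | COCOc1ccc([C@H]2Oc3cc(OCOC)c(Br)cc3C[C@@H]2O)cc1Br | intermediate
13 | (2R,3S)-6-bromo-2-[3-bromo-4-(methoxymethoxy)phenyl]-3-[(tert-butyldimethylsilyl)oxy]-7-(methoxymethoxy)chroman | COCOc1ccc([C@H]2Oc3cc(OCOC)c(Br)cc3C[C@@H]2O[Si](C)(C)C(C)(C)C)cc1Br | intermediate
14 | (2R,3S)-6-bromo-2-[3-bromo-4-(methoxymethoxy)phenyl]-3-[(tert-butyldimethylsilyl)oxy]-7-(methoxymethoxy)chroman-4-ol, mixture of C4 epimers | COCOc1ccc([C@H]2Oc3cc(OCOC)c(Br)cc3C(O)[C@@H]2O[Si](C)(C)C(C)(C)C)cc1Br | intermediate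
15 | (2R,3R)-6-bromo-2-[3-bromo-4-(methoxymethoxy)phenyl]-3-[(tert-butyldimethylsilyl)oxy]-7-(methoxymethoxy)chroman-4-one | COCOc1ccc([C@H]2Oc3cc(OCOC)c(Br)cc3C(=O)[C@@H]2O[Si](C)(C)C(C)(C)C)cc1Br | intermediate
16 | tributyl(3-methylbut-2-en-1-yl)stannane | CCCC[Sn](CCCC)(CCCC)CC=C(C)C | starting material
17 | (2R,3R)-3-[(tert-butyldimethylsilyl)oxy]-7-(methoxymethoxy)-2-[4-(methoxymethoxy)-3-(3-methylbut-2-en-1-yl)phenyl]-6-(3-methylbut-2-en-1-yl)chroman-4-one | COCOc1ccc([C@H]2Oc3cc(OCOC)c(CC=C(C)C)cc3C(=O)[C@@H]2O[Si](C)(C)C(C)(C)C)cc1CC=C(C)C | intermediate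
18 | Lespeflorin B1, (2R,3R)-3,7-dihydroxy-2-[4-hydroxy-3-(3-methylbut-2-en-1-yl)phenyl]-6-(3-methylbut-2-en-1-yl)chroman-4-one | CC(C)=CCc1cc([C@H]2Oc3cc(O)c(CC=C(C)C)cc3C(=O)[C@@H]2O)ccc1O | target

**Step count**

Total: 10 steps. Longest linear sequence: 8 steps (1, 2, 5, 6, 7, 8, 9, 10, from compound 1).

**Steps most likely to fail**

1. Step 5 (the step proposed as a new method).
 - What may go wrong: the quinone methide may condense with itself before it is trapped. After the C4–C3 bond has formed, the benzylic cation may lose boron instead of closing, or the alkenyl group may shift from boron to the methide carbon. The chiral anion may also discriminate the two faces poorly.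
 - Fallback: sets out from 3 and 5 and comes back at 12. It moves the C3 oxygen to a later hydroboration, so the dienophile is a plain 4-alkoxystyrene, the class for which the chiral Brønsted acid cycloaddition is established.
 - Wittig methylenation of 5 (Ph3P=CH2 from methyltriphenylphosphonium bromide and KOt-Bu, THF, 0 °C) gives 2-bromo-4-ethenyl-1-(methoxymethoxy)benzene F1.
 - Cycloaddition of F1 with the quinone methide from 3, under the conditions of step 5 with the acid antipode that gives the 2S product, should give (2S)-6-bromo-2-[3-bromo-4-(methoxymethoxy)phenyl]-7-(methoxymethoxy)chroman F2.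
 - Dehydrogenation with DDQ in dry 1,4-dioxane should give (2S)-6-bromo-2-[3-bromo-4-(methoxymethoxy)phenyl]-7-(methoxymethoxy)-2H-chromene F3. The lowest workable temperature is used, since 2-aryl-2H-chromenes can racemise by electrocyclic ring opening when heated.
 - Hydroboration of F3 with BH3·THF at 0 °C from the face away from the 2-aryl group, with boron at C3, followed by NaBO3·4H2O, returns the trans flavan-3-ol 12.

2. Step 8.
 - What may go wrong: hydride abstraction from C4 may be slow because the bromine lowers the donor strength of ring A. Abstraction of the C2 hydrogen may compete, or the C4 cation may lose the C3 proton and the C3 configuration with it.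
 - Fallback: sets out from 13 and comes back at 15. It replaces hydride abstraction by a quinone with a staged acetoxylation, acetate removal and alcohol oxidation.
 - Pb(OAc)4 in benzene/AcOH (rt to 50 °C), the classical C4 acetoxylation of flavan ethers, should give the 4-O-acetyl derivative of 14 (2,3-trans, C4 epimer mixture) F4.
 - Reductive removal of the acetate with i-Bu2AlH (CH2Cl2, −78 °C) avoids base and hence silyl migration between O3 and O4, and frees flavan-4-ol 14.
 - Dess–Martin periodinane (CH2Cl2, NaHCO3, rt) then oxidises 14 to ketone 15.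

3. Step 9.
 - What may go wrong: the prenyl group may couple through its γ-carbon (reverse prenylation). The second coupling may stall, or the hindered ortho-alkoxy bromides may undergo protodebromination.
 - Fallback: sets out from 15 and comes back at 17. It builds each prenyl group in two stages, so no ambident allyl metal is involved.
 - Stille coupling with allyltributylstannane (Pd(PPh3)4, DMF, 90 °C), which has no regiochemical choice, should give (2R,3R)-3-[(tert-butyldimethylsilyl)oxy]-7-(methoxymethoxy)-2-[4-(methoxymethoxy)-3-(prop-2-en-1-yl)phenyl]-6-(prop-2-en-1-yl)chroman-4-one F5.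
 - Cross-metathesis of both allyl groups with excess 2-methyl-2-butene (second-generation Grubbs catalyst (H2IMes)(PCy3)Cl2Ru=CHPh, CH2Cl2, 40 °C) then gives 17.

**Further compounds**

F1 | step 5 | 2-bromo-4-ethenyl-1-(methoxymethoxy)benzene | C=Cc1ccc(OCOC)c(Br)c1
F2 | step 5 | (2S)-6-bromo-2-[3-bromo-4-(methoxymethoxy)phenyl]-7-(methoxymethoxy)chroman | COCOc1ccc([C@H]2Oc3cc(OCOC)c(Br)cc3CC2)cc1Br
F3 | step 5 | (2S)-6-bromo-2-[3-bromo-4-(methoxymethoxy)phenyl]-7-(methoxymethoxy)-2H-chromene | COCOc1ccc([C@H]2Oc3cc(OCOC)c(Br)cc3C=C2)cc1Br
F4 | step 8 | 4-O-acetyl derivative of 14 (2,3-trans, C4 epimer mixture) | COCOc1ccc([C@H]2Oc3cc(OCOC)c(Br)cc3C(OC(C)=O)[C@@H]2O[Si](C)(C)C(C)(C)C)cc1Br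
F5 | step 9 | (2R,3R)-3-[(tert-butyldimethylsilyl)oxy]-7-(methoxymethoxy)-2-[4-(methoxymethoxy)-3-(prop-2-en-1-yl)phenyl]-6-(prop-2-en-1-yl)chroman-4-one | COCOc1ccc([C@H]2Oc3cc(OCOC)c(CC=C)cc3C(=O)[C@@H]2O[Si](C)(C)C(C)(C)C)cc1CC=C
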